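(The data are simulated for substances that don't exist; the scatter is artificial.)

| flask | substrate | second nucleophile | capture agent | gas | remark | time |
|---|---|---|---|---|---|---|
| zeta | 0.050 M | 0.050 M | 0.013 M | 19 mM (held) | run made earlier |  |
| gamma | 0.050 M | 0.050 M | 0.022 M | 19 mM (held) | run made earlier |  |
| beta | 0.050 M | 0.050 M | 0.037 M | 19 mM (held) | run made earlier |  |
| green | 0.050 M | 0.0500 M | 0.0120 M | 19 mM (held) |  | 4.0 h |
| blue | 0.050 M | 0.0500 M | 0.0250 M | 19 mM (held) |  | 4.0 h |
| amber | 0.050 M | 0.0500 M | 0.0500 M | 19 mM (held) |  | 4.0 h |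

| run | time / h | open intermediate / % | target / % | substrate / % |
|---|---|---|---|---|
| zeta | 0.250 | 0 | 1.8 | 66.7 |
| zeta | 0.417 | 0.4 | 3.4 | 51.5 |
| zeta | 0.833 | 0.4 | 5.5 | 26.1 |
| zeta | 1.33 | 0.1 | 5.9 | 11.9 |
| zeta | 3.00 | 0 | 8.5 | 0.8 |
| gamma | 0.500 | 0.3 | 4.6 | 44.3 |
| gamma | 1.00 | 0.3 | 5.6 | 20.4 |
| gamma | 1.50 | 0.1 | 6.2 | 9.0 |
| gamma | 2.50 | 0.6 | 6.9 | 2.0 |
| gamma | 3.00 | 0.2 | 7.4 | 1.0 |
| beta | 0.500 | 0.1 | 3.6 | 44.1 |
| beta | 1.00 | 0 | 6.4 | 19.1 |
| beta | 1.50 | 0 | 7.4 | 8.4 |
| beta | 2.50 | 0.8 | 7.6 | 1.7 |
| beta | 3.00 | 0 | 7.7 | 0.8 |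

(each reading ± 0.5 percentage points)

- at the start none of the gas is in solution
- "hardly changes" means that all values lie within two and a half points (for a concentration: within two and a half percent of the largest)

- [open intermediate] at the end for green, blue, amber, in this order
- the course of these numbers from the first flask to the last (hardly changes / falls all the way / rises all the way / rises, then falls / falls, then rises)

- In a one-step world the substrate, the limiting reagent, reappears whole as target, but the zeta run at 3.00 h reads 8.5% target beside 0.8% substrate, so my ledger for the charge holds an unread entry of 90.7%.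

- The substrate entry is the one I can integrate: first-order loss gives the fraction left as exp(-kt), and the readings give k = 1.60 h⁻¹ in the zeta run and 1.66 h⁻¹ in the beta run, so I expect 0.169% of the charge left at 4.0 h in each new flask.

- I call the feed the fraction of the charge entering the open intermediate per hour, which is k times the fraction left, and at 4.0 h I reckon it at 0.00269 h⁻¹.

- The open-intermediate entry is a steady-state one, since its readings sit near zero against a scatter of 0.5 percentage points: its stock is the feed times its lifetime, and the zeta reading of 0.4% at 0.417 h puts that lifetime under about 0.00487 h.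

- The target entry tests the capture agent: if capture were the main exit, the target of the zeta run would shrink to 2.99% in the beta run, yet the beta run reads more than that, 7.7%.

- So my books close on 0.169% substrate, target near 7.7%, the rest unread, and I commit to a flat row under about 0.00131% of the charge, which is 6.56 × 10⁻⁷ M.

- The forecast gives 1.000 × 10⁻⁷ M, 5.000 × 10⁻⁸ M and 2.500 × 10⁻⁸ M, a course that falls all the way, with a dependence on the capture agent that it calls “assumed from the name”, and there it parts from my flat row.

- The flasks give 3.49 × 10⁻⁸ M, 3.49 × 10⁻⁸ M and 3.49 × 10⁻⁸ M, a course that hardly changes.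

    open intermediate → solvolysis product (k = 54.0 min⁻¹)
    first nucleophile + open intermediate → target (k = 240 M⁻¹ min⁻¹)
    substrate → open intermediate (k = 0.0270 min⁻¹)
    gas ⇌ first nucleophile, rate k4*(csat - [first nucleophile]) (kL = 1.20 min⁻¹)
    second nucleophile + open intermediate → other capture product (k = 16.0 M⁻¹ min⁻¹)
    open intermediate + capture agent → trapped intermediate (k = 0.900 M⁻¹ min⁻¹)

- My feed of 0.00269 h⁻¹ stands in the green flask at 0.00248 h⁻¹, and dividing the green stock of 3.49 × 10⁻⁸ M, taken as a fraction of the charge, by that feed gives a lifetime of 0.0169 min, while the amber flask gives 0.0169 min the same way, with its capture agent at 0.0500 M against 0.0120 M in green. In the amber flask the open intermediate passes into solvolysis product at 54 min⁻¹, far faster than capture agent takes it, at 0.0450 min⁻¹.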